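The vessel is closed, stirred and isothermal, and before repeating the run I must decide how much partner to charge and what to watch.

| flask | substrate | partner | remark | time |
|---|---|---|---|---|
| Monday's | 0.050 M | 0.82 equiv | run made earlier |  |
| Sunday's | 0.050 M | 1.9 equiv | run made earlier |  |
| maple | 0.050 M | 0.700 equiv |  | 12 h |
| birch | 0.050 M | 1.40 equiv |  | 12 h |

- Monday's (time / h: target / %, substrate / %): 1.50: 4, 74; 3.00: 6, 51; 5.00: 13, 32; 6.00: 17, 26; 8.00: 20, 17
- Sunday's (time / h: target / %, substrate / %): 1.50: 4, 72; 3.00: 12, 53; 5.00: 20, 32; 6.00: 26, 26; 8.00: 29, 12

(standard deviation of a reading: 2 percentage points)

- which of the two there is more of at the end, maple (side product / target)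
- which of the two there is more of at the end, birch (side product / target)
- how much target is there at the end, in percent of the substrate charged: maple
- how much target is there at the end, in percent of the substrate charged: birch

- the numbers in the tables scatter by 2 percentage points (one standard deviation)

Substrate falls alike in both earlier runs, to 26% and 26% at 6.00 h, although their partner charges differ. I therefore read partner as absent from the substrate's own loss, take that loss as first order, and square that fraction for twice the time:

substrate left at 12 h = 6.76%

Partner shows in the split instead: at the last reading target is 20% in Monday's run and 29% in Sunday's. For each run I divide target by the rest of the substrate consumed, then by the equivalents of partner charged: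

Monday's: 0.387
Sunday's: 0.259
mean, S = 0.323

This S, a selectivity factor giving target over the rest of the substrate consumed for each equivalent of partner charged, is what I carry. Monday's value stands above Sunday's, and each rests on single readings that scatter by 2 percentage points, so I hold the mean as a rough figure. With r = S times the equivalents charged, target is the substrate consumed times r/(1+r):

maple: r = 0.226, target = 17.2%
birch: r = 0.452, target = 29.0%

Since r stays below one in birch, and lower in maple, I expect side product ahead in both, supposing it makes up most of the rest. I choose birch's charge, and I watch target against the substrate consumed.

The forecast gives 23% for maple, above my figure, and 32% for birch, with side product ahead in both, holding that “Partner instead controls what happens afterwards”.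

    partner + intermediate → target (k = 0.0448 L mol⁻¹ min⁻¹)
    intermediate → side product (k = 0.00470 min⁻¹)
    substrate → intermediate (k = 0.00381 min⁻¹)
    2 intermediate → homo product (k = 0.0546 L mol⁻¹ min⁻¹)

Maple gives 16.6% target and birch 29.2%, with side product ahead at 56.9% and 49.0%. At maple's end 7.45% still stands as intermediate, and target reaches 19.3% at 120 h, when substrate stands at 0%. Applied to that whole charge, S gives r/(1+r) = 18.4% for maple.

On birch's recipe with 3.50 equiv of partner, S gives r = 1.13, above one, and target = 49.5%. That flask gives 52.0% target, over 33.7% side product.

(The numbers in the tables stem from a simulated flask for an exercise.)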